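A factor of 35000 separates the step from starting material to target in the coldest flask, eta, from the same step in the hottest, alpha, and I start my reckoning with eta.

common to all: solid substrate 0.80 M; time 80 min
- alpha: temperature 90 °C
- gamma: temperature 60 °C
- eta: temperature 0 °C
- delta: temperature 30 °C

    starting material ⇌ other conformer (K1 = 19, k1 = 0.00590 /min, Ea1 = 109 kJ/mol, ΔH1 = −28.0 kJ/mol)
    starting material → target (k2 = 0.0371 /min, Ea2 = 96.0 kJ/mol)
    other conformer → isomer of the product (k3 = 0.151 /min, Ea3 = 93.0 kJ/mol)
    target ⇌ isomer of the product (K4 = 2.63, k4 = 0.0190 /min, Ea4 = 124 kJ/mol, ΔH4 = −18.0 kJ/mol)
    solid substrate ⇌ starting material, rate k5*(cs5 - [starting material]) while solid is left; crystals form when [starting material] > cs5 (cs5 = 0.50 M, k5 = 0.0483 /min)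
    2 starting material → homo dimer (k6 = 1.59 × 10⁻⁵ /M/min, Ea6 = 122 kJ/mol)
    (constants at 90 °C)

- a species is counted by the solid substrate in it: one homo dimer counts as two
- a step written with two of one species runs at k times the square of its concentration and takes two of it each time
- given per volume of solution although it is solid: solid substrate
- all constants are for 90 °C and move with temperature by the activation energies and enthalpies
- at the start none of the solid substrate is in solution
- in a conversion other conformer counts as not yet reacted
- what has only dissolved of solid substrate counts as not reacted

- the flask that comes out highest in amount of target, in percent of the solid substrate charged, or "all alike" when all lie within 1.5 percentage points (alpha / gamma / eta / delta / all alike)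
- target at the end, in percent of the solid substrate charged, alpha
- target at the end, in percent of the solid substrate charged, gamma
- target at the end, in percent of the solid substrate charged, eta
- target at the end, in percent of the solid substrate charged, delta

In eta the target-forming step has the constant 1.05 × 10⁻⁶ /min, so its time constant of 9.56 × 10⁵ min is far longer than the 80 min of the run, and hardly any starting material goes to target by this step. Dissolved starting material stands at or below the solubility, 0.50 M, since crystals form above it. The constant of eta times the solubility gives 5.23 × 10⁻⁷ M/min, which is the target formed per minute in the solution of eta standing at its solubility, my saturated rate. This is pseudo-zero-order growth: the target rises steadily while the solution stays full.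

Held for the whole run, the saturated rate gives a bound from above of 0.00523 % of the charge. The solution of eta fills with the time constant 20.7 min, so it loses at most that lag of saturated time. The remaining 59.3 min give a bound from below of 0.00388 %. In alpha the same ceiling comes to 186 % of the charge, above the charge itself, so there this bound tells me nothing.

The forecast names alpha, with 44.8 % in alpha, 7.5 % in gamma, 0.26 % in delta and 0.004 % in eta. For alpha it reckons that “Products total about 0.69 M”. Its value for eta lies inside my bracket.

The simulation gives alpha as highest, with 44.8 % in alpha, 7.53 % in gamma, 0.256 % in delta and 0 % in eta at the digits kept. Left for 800 min, eta holds 0.0510 % of target with 37.4 % of the charge still solid, and the saturated rate over that time less the lag gives 0.0510 %. The neighbour of eta charged with 0.48 M, a charge below the solubility, ends with 0 % as solid; the saturated rate over the same shortened time, taken on that smaller charge, gives 0.00646 %, and that flask stands at 0.00650 % of target.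

Its constants stand for no real mixture; the rest is arithmetic.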